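**Plan**

- Retrosynthesis: the C8–prenyl bond is cut first (it comes from an O5 prenyl ether by a para-Claisen–Cope shift), then the bond from C6 to C3 of the hexanoic acid chain (arylcopper plus a 4-propyl β-lactone), and last the two bonds O1–C2 and C3–C4 of the dihydropyran ring.
- Enabling feature (chroman numbering): O1–C2(Me)–C3(Me) is a trans butane-2,3-diyl unit held to the benzene ring twice, by the C4 methylene at C4a and by O1 at C8a. C4a lies between C5–O and C8a–O, so before ring closure the arene is a mirror-symmetric 2-substituted 5-methoxyresorcinol with two interchangeable oxygens, and the C4 unit matches a twofold-symmetric electrophile.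
- Forward order: the symmetric benzyl chloride and the (R,R)-cyclic sulfate give the chroman (the only ring to be built); MOM-directed C6 metalation and lactone opening attach the chain; a temporary dihydrocoumarin lactone is opened by methoxide and O-prenylated; the prenyl group is shifted to C8 and the methyl ester is hydrolysed.
- Stereochemistry: C2 and C3 come from (2R,3R)-butane-2,3-diol through two SN2 inversions; the side-chain centre comes from (S)-2-propyloxirane, carried unchanged into the β-lactone and inverted once by the arylcopper.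

Key step: step 6

Remark: (S)-2-propyloxirane is taken as a purchasable enantiopure epoxide (the product of hydrolytic kinetic resolution of the racemate), and the target is taken to be stable as the open hydroxy acid when set free at pH 4 and 0 °C.

**Route**

Step 1
Reactants: 1 2,4,6-trihydroxybenzaldehyde
Product: 2 2,6-dihydroxy-4-methoxybenzaldehyde
Conditions: Me2SO4 (1.0 equiv), K2CO3 (1.0 equiv), acetone, 0 °C to rt
Reagents that add atoms: dimethyl sulfate, COS(=O)(=O)OC
Why: Williamson O-methylation with one equivalent of base and electrophile should occur at the 4-hydroxyl, the most acidic and least hindered phenol (para to the formyl group), whereas the two ortho hydroxyls are flanked and chelated in turn by the carbonyl group.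

Step 2
Reactants: 2 2,6-dihydroxy-4-methoxybenzaldehyde
Product: 3 4-methoxy-2,6-bis(triisopropylsilyloxy)benzaldehyde
Conditions: TIPSOTf (2.3 equiv), 2,6-lutidine, CH2Cl2, 0 °C to rt
Reagents that add atoms: triisopropylsilyl trifluoromethanesulfonate, CC(C)[Si](OS(=O)(=O)C(F)(F)F)(C(C)C)C(C)C
Why: Silylation of phenols with a silyl triflate and a hindered pyridine base is reliable even for chelated ortho-hydroxybenzaldehydes, and the bulky silyl group is chosen with the later benzylic organometallic in mind.

Step 3
Reactants: 3 4-methoxy-2,6-bis(triisopropylsilyloxy)benzaldehyde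
Product: 4 [4-methoxy-2,6-bis(triisopropylsilyloxy)phenyl]methanol
Conditions: NaBH4, THF/EtOH, 0 °C
Reagents that add atoms: none
Why: Hydride reduction of an aryl aldehyde with NaBH4 should leave the aryl silyl ethers untouched at 0 °C, the alkoxide staying bound to boron so that silyl transfer to the benzylic oxygen is not expected.

Step 4
Reactants: 4 [4-methoxy-2,6-bis(triisopropylsilyloxy)phenyl]methanol
Product: 5 4-methoxy-2,6-bis(triisopropylsilyloxy)benzyl chloride
Conditions: MsCl, iPr2NEt, CH2Cl2, −10 °C to rt; filtered through a short silica pad and used at once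
Reagents that add atoms: methanesulfonyl chloride, CS(=O)(=O)Cl
Why: Mesylation of this electron-rich benzylic alcohol gives a sulfonate that should be displaced at once by the chloride set free (chlorodehydroxylation via the mesylate), under non-acidic conditions that spare the silyl ethers.

Step 5
Reactants: 6 (2R,3R)-butane-2,3-diol
Product: 8 (4R,5R)-4,5-dimethyl-1,3,2-dioxathiolane 2,2-dioxide, via cyclic sulfite 7 (not isolated)
Conditions: SOCl2, CH2Cl2, 0 °C to reflux; then RuCl3·3H2O (0.5 mol%), NaIO4, MeCN/H2O, 0 °C
Reagents that add atoms: thionyl chloride, O=S(Cl)Cl; sodium periodate, [Na+].[O-]I(=O)(=O)=O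
Why: Cyclic sulfite formation and oxidation at sulfur by RuO4 made in the flask from catalytic RuCl3 and NaIO4 is the standard route to 1,2-cyclic sulfates, and no bond to either stereocentre is broken.

Step 6
Reactants: 5 4-methoxy-2,6-bis(triisopropylsilyloxy)benzyl chloride; 8 (4R,5R)-4,5-dimethyl-1,3,2-dioxathiolane 2,2-dioxide
Product: 12 (2S,3R)-7-methoxy-2,3-dimethylchroman-5-ol, via benzylmagnesium chloride 9 (not isolated), via silylated sulfate monoester 10 (not isolated), via bis-phenoxide sulfate 11 (not isolated)
Conditions: activated Mg turnings, THF, 0 °C, slow addition of 5, solution decanted from excess Mg; then 8 (0.8 equiv), CuI (10 mol%), THF, −40 to 0 °C; MeOH (to quench excess 9); then Bu4NF (3 equiv), degassed THF/DMF, rt to 65 °C; aq. NH4Cl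
Reagents that add atoms: none
Why: Proposed new method: the benzylic Grignard reagent 9, turned into a benzylcopper species by catalytic CuI, should attack one carbon of cyclic sulfate 8 in an SN2 fashion anti to the departing oxygen to give sulfate monoester 10, and fluoride then strips both silyl groups so that one phenoxide of 11 displaces the secondary sulfate at the other carbon; the closest known reactions are the copper-catalysed opening of 1,2-cyclic sulfates by Grignard reagents and the double displacement of cyclic sulfates by bis-nucleophiles such as malonate (cyclopropanes) or primary amines (aziridines), whereas this carbon-then-phenoxide pairing in one flask is new. The dihydropyran ring closes by 6-exo-tet O-alkylation. C3 is fixed by inversion at the carbon attacked by the benzyl group and C2 by inversion in the phenoxide closure, so the (4R,5R) sulfate is transcribed into the (2S,3R) trans pair without any chiral reagent. No regiochemical choice arises, because the twofold axis of 8 makes its two carbons equivalent and the mirror plane of the arene makes the two phenoxides equivalent, the unused one ending as the C5 hydroxyl. The step needs substitution to win over elimination, attack at sulfur, Wurtz coupling and oxygen-to-carbon silyl shift; copper catalysis, the chloride counter-ion, slow formation of 9 at 0 °C and the bulky triisopropylsilyl groups are there to secure this.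

Step 7
Reactants: 12 (2S,3R)-7-methoxy-2,3-dimethylchroman-5-ol
Product: 13 (2S,3R)-7-methoxy-5-(methoxymethoxy)-2,3-dimethylchroman
Conditions: MOMCl, iPr2NEt, CH2Cl2, 0 °C to rt
Reagents that add atoms: chloromethyl methyl ether, COCCl
Why: O-Alkylation of the free phenol with MOMCl installs an acetal that serves both as protecting group and as the strongest ortho-directing group on the ring for the coming metalation.

Step 8
Reactants: 14 (S)-2-propyloxirane
Product: 15 (S)-4-propyloxetan-2-one
Conditions: CO (60 bar), [(Ph3P)2N][Co(CO)4] (2 mol%), BF3·OEt2 (2 mol%), 1,2-dimethoxyethane, 80 °C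
Reagents that add atoms: carbon monoxide, [C-]#[O+]
Why: In this ring-expanding carbonylation of a terminal epoxide the cobaltate opens the Lewis-acid-activated epoxide at the unsubstituted CH2 carbon, CO inserts and the alkoxide closes onto the acyl cobalt, so the C–O bond at the stereocentre is never broken and the (S) configuration is retained.

Step 9
Reactants: 13 (2S,3R)-7-methoxy-5-(methoxymethoxy)-2,3-dimethylchroman; 15 (S)-4-propyloxetan-2-one
Product: 18 (3R)-3-[(2S,3R)-7-methoxy-5-(methoxymethoxy)-2,3-dimethylchroman-6-yl]hexanoic acid, via aryllithium 16 (not isolated), via arylmagnesium bromide 17 (not isolated)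
Conditions: n-BuLi, THF, 0 °C; MgBr2·OEt2, −30 °C; then 15 (1.3 equiv), CuBr·SMe2 (10 mol%), THF/Me2S, −30 to 0 °C; cold 1 M HCl
Reagents that add atoms: none
Why: Coordination-directed ortho-lithiation should take place at C6 between the methoxymethoxy and methoxy groups (the chelating acetal outweighing the ring oxygen that flanks C8), and after transmetalation the arylmagnesium reagent opens the β-lactone at its alkyl-oxygen carbon under copper catalysis (SN2 ring opening of a β-lactone by an organocopper species), so the new benzylic centre is formed by inversion of the (S) lactone carbon and is R.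

Step 10
Reactants: 18 (3R)-3-[(2S,3R)-7-methoxy-5-(methoxymethoxy)-2,3-dimethylchroman-6-yl]hexanoic acid
Product: 20 (4R,8S,9R)-5-methoxy-8,9-dimethyl-4-propyl-3,4,9,10-tetrahydro-2H,8H-pyrano[2,3-f]chromen-2-one, via hydroxy methyl ester 19 (not isolated)
Conditions: HCl (3 M in MeOH), 45 °C; evaporate; then TsOH·H2O (10 mol%), PhMe, 90 °C
Reagents that add atoms: none
Why: Acid-catalysed acetal exchange removes the MOM group (methanol captures the methoxymethyl cation as dimethoxymethane and keeps it off the electron-rich ring) while Fischer esterification occurs, and acid-catalysed transesterification then closes the six-membered aryl lactone, which turns the ester and lactone mixture into one isolable compound.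

Step 11
Reactants: 20 (4R,8S,9R)-5-methoxy-8,9-dimethyl-4-propyl-3,4,9,10-tetrahydro-2H,8H-pyrano[2,3-f]chromen-2-one; 21 prenyl bromide (1-bromo-3-methylbut-2-ene)
Product: 23 methyl (3R)-3-[(2S,3R)-7-methoxy-2,3-dimethyl-5-(3-methylbut-2-enyloxy)chroman-6-yl]hexanoate, via sodium phenoxide methyl ester 22 (not isolated)
Conditions: NaOMe (1.05 equiv), MeOH/THF, 0 °C to rt; evaporate to dryness; then 21 (1.2 equiv), DMF, 0 °C to rt
Reagents that add atoms: sodium methoxide, [Na+].[O-]C
Why: Methoxide opens the aryl lactone by acyl substitution (transesterification), which runs to completion because the phenoxide set free is a far weaker base than methoxide, and Williamson O-alkylation of that phenoxide by one equivalent of prenyl bromide in a dipolar aprotic solvent should give the prenyl ether, the side-chain stereocentre lying β to the ester and so being safe from enolisation.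

Step 12
Reactants: 23 methyl (3R)-3-[(2S,3R)-7-methoxy-2,3-dimethyl-5-(3-methylbut-2-enyloxy)chroman-6-yl]hexanoate
Product: 26 methyl (3R)-3-[(2S,3R)-5-hydroxy-7-methoxy-2,3-dimethyl-8-(3-methylbut-2-enyl)chroman-6-yl]hexanoate, via ortho-dienone 24 (not isolated), via para-dienone 25 (not isolated)
Conditions: N,N-diethylaniline, 190 °C, sealed tube, argon
Reagents that add atoms: none
Why: Because both ortho carbons (C4a and C6) are substituted, the aromatic Claisen rearrangement of the prenyl ether gives an ortho-dienone that cannot enolise, a Cope shift then carries the allyl unit on to C8 with restoration of the normal prenyl connectivity, and tautomerisation returns the phenol (para-Claisen–Cope sequence), no stereocentre of the product being involved.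

Step 13
Reactants: 26 methyl (3R)-3-[(2S,3R)-5-hydroxy-7-methoxy-2,3-dimethyl-8-(3-methylbut-2-enyl)chroman-6-yl]hexanoate
Product: 27 (3R)-3-[(2S,3R)-5-hydroxy-7-methoxy-2,3-dimethyl-8-(3-methylbut-2-enyl)chroman-6-yl]hexanoic acid
Conditions: LiOH, THF/MeOH/H2O, rt; then 0.5 M HCl to pH 4, 0 °C
Reagents that add atoms: lithium hydroxide, [Li+].[OH-]
Why: Saponification of the methyl ester (and of any aryl lactone formed thermally in step 12, which gives the same product) followed by mild acidification should release the hydroxy acid without touching the three stereocentres or the prenyl group.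

**Compound list**

1 | 2,4,6-trihydroxybenzaldehyde | O=Cc1c(O)cc(O)cc1O | starting material
2 | 2,6-dihydroxy-4-methoxybenzaldehyde | COc1cc(O)c(C=O)c(O)c1 | intermediate
3 | 4-methoxy-2,6-bis(triisopropylsilyloxy)benzaldehyde | COc1cc(O[Si](C(C)C)(C(C)C)C(C)C)c(C=O)c(O[Si](C(C)C)(C(C)C)C(C)C)c1 | intermediate
4 | [4-methoxy-2,6-bis(triisopropylsilyloxy)phenyl]methanol | COc1cc(O[Si](C(C)C)(C(C)C)C(C)C)c(CO)c(O[Si](C(C)C)(C(C)C)C(C)C)c1 | intermediate
5 | 4-methoxy-2,6-bis(triisopropylsilyloxy)benzyl chloride | COc1cc(O[Si](C(C)C)(C(C)C)C(C)C)c(CCl)c(O[Si](C(C)C)(C(C)C)C(C)C)c1 | intermediate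
6 | (2R,3R)-butane-2,3-diol | C[C@@H](O)[C@@H](C)O | starting material
7 | (4R,5R)-4,5-dimethyl-1,3,2-dioxathiolane 2-oxide (cyclic sulfite, not isolated) | C[C@H]1OS(=O)O[C@@H]1C | intermediate
8 | (4R,5R)-4,5-dimethyl-1,3,2-dioxathiolane 2,2-dioxide (cyclic sulfate) | C[C@H]1OS(=O)(=O)O[C@@H]1C | intermediate
9 | [4-methoxy-2,6-bis(triisopropylsilyloxy)benzyl]magnesium chloride (not isolated) | COc1cc(O[Si](C(C)C)(C(C)C)C(C)C)c(C[Mg]Cl)c(O[Si](C(C)C)(C(C)C)C(C)C)c1 | intermediate
10 | chloromagnesium (2R,3R)-4-[4-methoxy-2,6-bis(triisopropylsilyloxy)phenyl]-3-methylbutan-2-yl sulfate (not isolated) | COc1cc(O[Si](C(C)C)(C(C)C)C(C)C)c(C[C@@H](C)[C@@H](C)OS(=O)(=O)[O-])c(O[Si](C(C)C)(C(C)C)C(C)C)c1.[Mg+2].[Cl-] | intermediate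
11 | (2R,3R)-4-(4-methoxy-2,6-dioxidophenyl)-3-methylbutan-2-yl sulfate, mixed tetrabutylammonium/magnesium salt (not isolated) | COc1cc([O-])c(C[C@@H](C)[C@@H](C)OS(=O)(=O)[O-])c([O-])c1.CCCC[N+](CCCC)(CCCC)CCCC.CCCC[N+](CCCC)(CCCC)CCCC.[Mg+2].[Cl-] | intermediate
12 | (2S,3R)-7-methoxy-2,3-dimethylchroman-5-ol | COc1cc(O)c2c(c1)O[C@@H](C)[C@H](C)C2 | intermediate
13 | (2S,3R)-7-methoxy-5-(methoxymethoxy)-2,3-dimethylchroman | COc1cc(OCOC)c2c(c1)O[C@@H](C)[C@H](C)C2 | intermediate
14 | (S)-2-propyloxirane | CCC[C@H]1CO1 | starting material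
15 | (S)-4-propyloxetan-2-one | CCC[C@H]1CC(=O)O1 | intermediate
16 | [(2S,3R)-7-methoxy-5-(methoxymethoxy)-2,3-dimethylchroman-6-yl]lithium (not isolated) | COc1c([Li])c(OCOC)c2c(c1)O[C@@H](C)[C@H](C)C2 | intermediate
17 | [(2S,3R)-7-methoxy-5-(methoxymethoxy)-2,3-dimethylchroman-6-yl]magnesium bromide (not isolated) | COc1c([Mg]Br)c(OCOC)c2c(c1)O[C@@H](C)[C@H](C)C2 | intermediate
18 | (3R)-3-[(2S,3R)-7-methoxy-5-(methoxymethoxy)-2,3-dimethylchroman-6-yl]hexanoic acid | CCC[C@H](CC(=O)O)c1c(OCOC)c2c(cc1OC)O[C@@H](C)[C@H](C)C2 | intermediate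
19 | methyl (3R)-3-[(2S,3R)-5-hydroxy-7-methoxy-2,3-dimethylchroman-6-yl]hexanoate (not isolated) | CCC[C@H](CC(=O)OC)c1c(O)c2c(cc1OC)O[C@@H](C)[C@H](C)C2 | intermediate
20 | (4R,8S,9R)-5-methoxy-8,9-dimethyl-4-propyl-3,4,9,10-tetrahydro-2H,8H-pyrano[2,3-f]chromen-2-one (dihydrocoumarin lactone between O5 and the chain carboxyl) | CCC[C@@H]1CC(=O)Oc2c1c(OC)cc1O[C@@H](C)[C@H](C)Cc12 | intermediate
21 | prenyl bromide (1-bromo-3-methylbut-2-ene) | CC(C)=CCBr | starting material
22 | sodium salt of methyl (3R)-3-[(2S,3R)-7-methoxy-2,3-dimethyl-5-oxidochroman-6-yl]hexanoate (not isolated) | CCC[C@H](CC(=O)OC)c1c([O-])c2c(cc1OC)O[C@@H](C)[C@H](C)C2.[Na+] | intermediate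
23 | methyl (3R)-3-[(2S,3R)-7-methoxy-2,3-dimethyl-5-(3-methylbut-2-enyloxy)chroman-6-yl]hexanoate | CCC[C@H](CC(=O)OC)c1c(OCC=C(C)C)c2c(cc1OC)O[C@@H](C)[C@H](C)C2 | intermediate
24 | methyl (3R)-3-[(2S,3R)-7-methoxy-2,3-dimethyl-4a-(2-methylbut-3-en-2-yl)-5-oxo-3,4,4a,5-tetrahydro-2H-chromen-6-yl]hexanoate (ortho-dienone, either configuration at C4a; the C6 regioisomer would react on alike; not isolated) | CCC[C@H](CC(=O)OC)C1C(=O)C2(C(C)(C)C=C)C(=CC=1OC)O[C@@H](C)[C@H](C)C2 | intermediate
25 | methyl (3R)-3-[(2S,3R)-7-methoxy-2,3-dimethyl-8-(3-methylbut-2-enyl)-5-oxo-3,4,5,8-tetrahydro-2H-chromen-6-yl]hexanoate (para-dienone, either configuration at C8; not isolated) | CCC[C@H](CC(=O)OC)C1C(=O)C2=C(C(CC=C(C)C)C=1OC)O[C@@H](C)[C@H](C)C2 | intermediate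
26 | methyl (3R)-3-[(2S,3R)-5-hydroxy-7-methoxy-2,3-dimethyl-8-(3-methylbut-2-enyl)chroman-6-yl]hexanoate | CCC[C@H](CC(=O)OC)c1c(O)c2c(c(CC=C(C)C)c1OC)O[C@@H](C)[C@H](C)C2 | intermediate
27 | (3R)-3-[(2S,3R)-5-hydroxy-7-methoxy-2,3-dimethyl-8-(3-methylbut-2-enyl)chroman-6-yl]hexanoic acid | CCC[C@H](CC(=O)O)c1c(O)c2c(c(CC=C(C)C)c1OC)O[C@@H](C)[C@H](C)C2 | target

**Count**

Total: 13 steps. Longest linear sequence: 11 steps (steps 1 to 4, 6, 7, 9 to 13); steps 5 and 8 make the two side components.

**Steps most likely to fail**

Step 6. The ring closure may stall: the sulfate monoester may resist displacement by the phenoxide or eliminate, and before that Wurtz homocoupling may consume the benzyl chloride during magnesium insertion. The fallback sets out from 5 and uses a stepwise, separately activated closure. The same benzylcopper reagent (via 9, CuI catalysis, THF, −30 °C) would open commercial (2R,3R)-2,3-dimethyloxirane with inversion at the attacked carbon, a standard epoxide opening, to give (2R,3R)-4-[4-methoxy-2,6-bis(triisopropylsilyloxy)phenyl]-3-methylbutan-2-ol F1. Bu4NF in THF would remove both silyl groups to give 2-[(2R,3R)-3-hydroxy-2-methylbutyl]-5-methoxybenzene-1,3-diol F2. A Mitsunobu etherification (PPh3, diisopropyl azodicarboxylate, THF, 0 °C, high dilution) would then close the dihydropyran ring with inversion at the carbinol carbon. This comes back to the route at 12 with the same (2S,3R) configuration.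

Step 9. The SN2 opening at the secondary lactone carbon by a doubly ortho-substituted arylcopper may be slow, so that attack at the acyl carbon or elimination to hex-2-enoic acid takes over. The fallback sets out from 13 and replaces the stereospecific substitution by an auxiliary-controlled conjugate addition. (E)-Hex-2-enoyl chloride and lithiated (S)-4-phenyl-1,3-oxazolidin-2-one would give (4S)-3-[(2E)-hex-2-enoyl]-4-phenyl-1,3-oxazolidin-2-one F3. Arylmagnesium bromide 17, made from 13 as before and combined with CuBr·SMe2 (1 equiv, THF/Me2S, −20 °C), should add to the magnesium-chelated s-cis enoyl imide from the face opposite the phenyl group. This would give (4S)-3-[(3R)-3-[(2S,3R)-7-methoxy-5-(methoxymethoxy)-2,3-dimethylchroman-6-yl]hexanoyl]-4-phenyl-1,3-oxazolidin-2-one F4. Cleavage with LiOH and H2O2 (THF/H2O, 0 °C) returns the auxiliary and comes back to the route at 18.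

Step 12. At the temperature needed for the double sigmatropic shift the O-prenyl group may be lost by ether cleavage, or the ortho-dienone may be diverted before the Cope shift. The fallback sets out from 20 and puts the prenyl group on by cross-coupling. In lactone 20 the only free aromatic position is C8, so N-bromosuccinimide (MeCN, 0 °C) should give (4R,8S,9R)-6-bromo-5-methoxy-8,9-dimethyl-4-propyl-3,4,9,10-tetrahydro-2H,8H-pyrano[2,3-f]chromen-2-one F5. A Stille coupling with tributyl(3-methylbut-2-enyl)stannane (Pd(PPh3)4, a zerovalent palladium complex, DMF, 90 °C) would give (4R,8S,9R)-5-methoxy-8,9-dimethyl-6-(3-methylbut-2-enyl)-4-propyl-3,4,9,10-tetrahydro-2H,8H-pyrano[2,3-f]chromen-2-one F6. Opening of the lactone with LiOH (THF/H2O, then pH 4 at 0 °C) comes back to the route at 27.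

**Further compounds**

F1 | step 6 | (2R,3R)-4-[4-methoxy-2,6-bis(triisopropylsilyloxy)phenyl]-3-methylbutan-2-ol | COc1cc(O[Si](C(C)C)(C(C)C)C(C)C)c(C[C@@H](C)[C@@H](C)O)c(O[Si](C(C)C)(C(C)C)C(C)C)c1
F2 | step 6 | 2-[(2R,3R)-3-hydroxy-2-methylbutyl]-5-methoxybenzene-1,3-diol | COc1cc(O)c(C[C@@H](C)[C@@H](C)O)c(O)c1
F3 | step 9 | (4S)-3-[(2E)-hex-2-enoyl]-4-phenyl-1,3-oxazolidin-2-one | CCC/C=C/C(=O)N1[C@@H](c2ccccc2)COC1=O
F4 | step 9 | (4S)-3-[(3R)-3-[(2S,3R)-7-methoxy-5-(methoxymethoxy)-2,3-dimethylchroman-6-yl]hexanoyl]-4-phenyl-1,3-oxazolidin-2-one | CCC[C@H](CC(=O)N1[C@@H](c2ccccc2)COC1=O)c1c(OCOC)c2c(cc1OC)O[C@@H](C)[C@H](C)C2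
F5 | step 12 | (4R,8S,9R)-6-bromo-5-methoxy-8,9-dimethyl-4-propyl-3,4,9,10-tetrahydro-2H,8H-pyrano[2,3-f]chromen-2-one | CCC[C@@H]1CC(=O)Oc2c1c(OC)c(Br)c1O[C@@H](C)[C@H](C)Cc12
F6 | step 12 | (4R,8S,9R)-5-methoxy-8,9-dimethyl-6-(3-methylbut-2-enyl)-4-propyl-3,4,9,10-tetrahydro-2H,8H-pyrano[2,3-f]chromen-2-one | CCC[C@@H]1CC(=O)Oc2c1c(OC)c(CC=C(C)C)c1O[C@@H](C)[C@H](C)Cc12
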